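Late times first: each product takes one partner, so c_product in the south-east flask has a ceiling of 0.0480 M, or 24.0% of the starting material charged. By its charge the partner is the limiting reagent there, 0.0480 M against 0.200 M of starting material.

| flask | starting material | partner | free catalyst | time |
|---|---|---|---|---|
| north-west | 0.200 M | 0.220 M | 0.0100 M |  |
| north-east | 0.0800 M | 0.100 M | 0.0100 M |  |
| south | 0.200 M | 0.110 M | 0.0100 M |  |
| south-east | 0.200 M | 0.0480 M | 0.0100 M | 3.2 h |

| run | time / h | [product] / M |
|---|---|---|
| north-west run | 0.24 | 0.0129 |
| north-west run | 0.74 | 0.0359 |
| north-west run | 1.4 | 0.0607 |
| north-west run | 2.2 | 0.0827 |
| north-west run | 3.2 | 0.0930 |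
| north-east run | 0.24 | 6 × 10⁻⁴ |
| north-east run | 0.74 | 0.0055 |
| north-east run | 1.4 | 0.0105 |
| north-east run | 2.2 | 0.0150 |
| north-east run | 3.2 | 0.0206 |
| south run | 0.24 | 0.0049 |
| south run | 0.74 | 0.0159 |
| south run | 1.4 | 0.0271 |
| south run | 2.2 | 0.0330 |
| south run | 3.2 | 0.0437 |

(standard deviation of a reading: 0.001 M)

- reaction order in [starting material] at the outset, round the charge of the north-west run, defined at two percent of the starting material turned into product (one fixed amount of product, the same in the runs compared)
- reaction order in [partner] at the outset, round the charge of the north-west run, defined at two percent of the starting material turned into product
- product in the south-east run at 3.2 h, as a share of the starting material charged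

- Overall: starting material + partner -> product, with free catalyst as catalyst.
- Constant volume, constant temperature.
- "The second partner" is partner.
- An order is taken over about fifteen percent of the charge, up and down.

How far towards that ceiling does this flask get in 3.2 h? With starting material charged in excess, I treat the partner as pseudo-first-order and take the order in starting material as one. For the south run at 3.2 h I get 0.888 /M/h for the pair constant: the log of partner charged over partner left, divided by the time and by the mean c_starting material, taken as the charge less half the product.

Does it depend on the partner? The north-west run, at the same time and with twice the partner, gives 1.12 /M/h. Read across these two runs at this one time, that is an apparent power of 0.333 in c_partner. The two runs also differ in product, 0.0930 M against 0.0437 M, so I carry this power as a working scaling and not as an order.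

With that working scaling, the pair constant for the south-east charge comes to 0.674 /M/h. If a third of the partner turns, the mean c_starting material is 0.192 M, and the partner decays at 0.129 /h. Over 3.2 h that turns 33.9% of the partner, so I commit to 8.14% of the starting material charged.

The forecast gives more than my figure, 9% (range 7% to 10.8%), with orders of 1 in starting material and 1.4 in partner. Of the low late points it says: “which hints at an outlier, late deactivation or reversibility”.

The south-east flask gives 8.00%, and these are the steps behind it:

    2 free catalyst ⇌ catalyst dimer, settled at all times (2110 /M)
    catalyst dimer + starting material + partner → product + catalyst dimer (250.2 /M²/h)
    2 starting material → homo dimer (2.156 /M/h)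
    starting material + partner + product → 2 product (39.60 /M²/h)

The orders at the outset are 1.0 in starting material and 1.1 in partner, and the best power-law order in partner across the runs is 1.5. Read back from the south-east share, the pair constant is 0.660 /M/h, against 0.674 /M/h reckoned. The working scaling, taken to the 0.100 M of partner in the north-east run, gives 0.860 /M/h, which puts a quarter of that run's starting material turned at 3.71 h; the north-east run reaches it at 3.36 h.

Readings and results are simulated on assumed constants.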